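The route cuts ring A between C6 and C7. These neighbouring oxygen-bearing carbons are both aldehyde (acceptor) carbons in the open form, so one must be made a donor. A triazolylidene carbene does this on a 6-aryl-4-pyranone whose C3 glyoxal supplies C5 and C6 and whose C2 oxoethyl arm supplies C8 and C7. The benzoin closure forms C6–C7, and the acyloin is a tautomer of the 5,6,7-trihydroxybenzene, so ring A and its three phenols appear in one operation. The pyranone comes from an arylpropynoic acid and tert-butyl acetoacetate; the glyoxal is carried as a dimethyl acetal and the acetaldehyde as an enamine until the step before.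

Key step: step 9

Remark: tert-butyl acetoacetate is used instead of the methyl ester so that the C3 acid is freed by acid; hydroxide or carbanions would open the 4-pyranone or deprotonate its C2 methyl. Compound 17 is drawn as the free dialdehyde but should exist largely as the glyoxal hydrate and partly as the side-chain enol.

Step 1
Reactants: 1 1,2,3,4-tetramethoxybenzene
Product: 2 1-iodo-2,3,4,5-tetramethoxybenzene
Conditions: NIS (1.0 equiv), TFA (cat.), MeCN, 0 °C → rt
Reagents that add atoms: N-iodosuccinimide, O=C1CCC(=O)N1I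
Why: Electrophilic aromatic iodination of a very electron-rich arene whose two free positions are equivalent by symmetry, so only one mono-iodide can form.

Step 2
Reactants: 2 1-iodo-2,3,4,5-tetramethoxybenzene, 3 propiolic acid (prop-2-ynoic acid)
Product: 4 3-(2,3,4,5-tetramethoxyphenyl)prop-2-ynoic acid
Conditions: Pd(PPh3)4 (3 mol %), DBU (2.4 equiv), DMSO, 35 °C; acidic work-up
Reagents that add atoms: none
Why: Copper-free Sonogashira coupling of an aryl iodide with propiolic acid, run near room temperature so that the alkynyl carboxylate should not decarboxylate.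

Step 3
Reactants: 4 3-(2,3,4,5-tetramethoxyphenyl)prop-2-ynoic acid, 5 tert-butyl acetoacetate
Product: 8 tert-butyl 2-methyl-4-oxo-6-(2,3,4,5-tetramethoxyphenyl)-4H-pyran-3-carboxylate, via arylpropynoyl chloride 6 (not isolated), via open-chain C-acylated keto ester 7 (not isolated)
Conditions: 1-chloro-N,N,2-trimethylprop-1-en-1-amine, CH2Cl2, 0 °C → rt; then 5, MgCl2, pyridine, CH2Cl2, 0 °C → rt; then Et3N (cat.), rt
Reagents that add atoms: none
Why: Claisen-type C-acylation of the magnesium chelate of the β-keto ester, followed by 6-endo-dig intramolecular oxa-Michael addition of the acetyl enol oxygen to the ynone, in which only the ketone oxygen can cyclise and so the methyl must end at C2 and the ester at C3.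

Step 4
Reactants: 8 tert-butyl 2-methyl-4-oxo-6-(2,3,4,5-tetramethoxyphenyl)-4H-pyran-3-carboxylate
Product: 9 2-methyl-4-oxo-6-(2,3,4,5-tetramethoxyphenyl)-4H-pyran-3-carboxylic acid
Conditions: TFA/CH2Cl2 (1:3), rt
Reagents that add atoms: none
Why: Acidolysis of the tert-butyl ester with loss of isobutene frees the acid without any nucleophile or base that could attack the pyranone.

Step 5
Reactants: 9 2-methyl-4-oxo-6-(2,3,4,5-tetramethoxyphenyl)-4H-pyran-3-carboxylic acid, 10 (trimethylsilyl)diazomethane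
Product: 12 3-(2-diazoacetyl)-2-methyl-6-(2,3,4,5-tetramethoxyphenyl)-4H-pyran-4-one, via pyranone-3-carbonyl chloride 11 (not isolated)
Conditions: 1-chloro-N,N,2-trimethylprop-1-en-1-amine, CH2Cl2, 0 °C → rt; then 10 (2.2 equiv), THF/MeCN, 0 °C → rt; aq. NaHCO3 work-up
Reagents that add atoms: none
Why: Acylation of the diazoalkane by an acid chloride (the diazoketone-forming half of the Arndt–Eistert sequence), in which a second equivalent of 10 takes up HCl so that no amine base is present to turn the acid chloride into a vinylogous ketene through the C2 methyl, and the C-silyl group is lost on work-up.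

Step 6
Reactants: 12 3-(2-diazoacetyl)-2-methyl-6-(2,3,4,5-tetramethoxyphenyl)-4H-pyran-4-one
Product: 14 3-(2,2-dimethoxyacetyl)-2-methyl-6-(2,3,4,5-tetramethoxyphenyl)-4H-pyran-4-one, via glyoxal 13 (not isolated)
Conditions: DMDO (1.2 equiv), acetone, 0 °C; evaporate; then HC(OMe)3, MeOH, TsOH (cat.), rt → 40 °C
Reagents that add atoms: trimethyl orthoformate, COC(OC)OC; methanol, CO
Why: Dioxirane oxygen transfer to the diazo carbon with loss of N2 gives the α-keto aldehyde under neutral conditions, and acid-catalysed acetalisation then protects only the aldehyde, because the flanked ketone and the vinylogous-ester ring carbonyl should not ketalise.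

Step 7
Reactants: 14 3-(2,2-dimethoxyacetyl)-2-methyl-6-(2,3,4,5-tetramethoxyphenyl)-4H-pyran-4-one, 15 N,N-dimethylformamide dimethyl acetal
Product: 16 3-(2,2-dimethoxyacetyl)-2-[(E)-2-(dimethylamino)ethenyl]-6-(2,3,4,5-tetramethoxyphenyl)-4H-pyran-4-one
Conditions: 15 (3 equiv), N-methylimidazole (cat.), toluene, 90 °C
Reagents that add atoms: none
Why: Enamination of the vinylogously acidic C2 methyl (activated by the ring carbonyl and the C3 acyl group) by the amide acetal gives the push–pull E-enamine, and the acetal carbon has no CH2 or CH3 that could compete.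

Step 8
Reactants: 16 3-(2,2-dimethoxyacetyl)-2-[(E)-2-(dimethylamino)ethenyl]-6-(2,3,4,5-tetramethoxyphenyl)-4H-pyran-4-one
Product: 17 2-oxo-2-[4-oxo-2-(2-oxoethyl)-6-(2,3,4,5-tetramethoxyphenyl)-4H-pyran-3-yl]acetaldehyde
Conditions: 2 M aq. HCl/THF (1:1), 0 °C → 40 °C; extract (EtOAc), dry, use at once
Reagents that add atoms: water, O
Why: Acid hydrolysis of the enamine and of the dimethyl acetal releases both aldehydes in one operation, the dimethylammonium salt is left in the aqueous phase, and the dialdehyde is taken on crude so that it exists only briefly.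

Step 9
Reactants: 17 2-oxo-2-[4-oxo-2-(2-oxoethyl)-6-(2,3,4,5-tetramethoxyphenyl)-4H-pyran-3-yl]acetaldehyde
Product: 19 5,6,7-trihydroxy-2-(2,3,4,5-tetramethoxyphenyl)-4H-chromen-4-one, via ring-A acyloin 18 (not isolated)
Conditions: 2-(pentafluorophenyl)-6,7-dihydro-5H-pyrrolo[2,1-c][1,2,4]triazol-2-ium tetrafluoroborate (20 mol %), NaOAc (30 mol %), 4 Å molecular sieves, degassed THF, rt, argon; then dilute aq. HCl
Reagents that add atoms: none
Why: Proposed new method: the carbene adds to one aldehyde of 17, proton transfer gives the nucleophilic amino enol, this acyl anion equivalent attacks the other aldehyde carbon to form the C6–C7 bond, and loss of the carbene leaves acyloin 18, which enolises through its C5 ketone and C8 methylene to the trihydroxybenzene ring of 19 at unchanged oxidation level. The closest known reaction type is the carbene-catalysed intramolecular crossed benzoin (acyloin) cyclisation of dialdehydes and keto aldehydes, which has not been shown for a glyoxal paired with an enolisable aldehyde followed by aromatisation. Ring A closes in a 6-exo-trig mode. The carbinol stereocentre of 18 is transient and is erased on aromatisation, so nothing needs to control it. The step needs the acyl anion pathway to be faster than aldol attack of the acidic C8 methylene on the glyoxal (a five-membered closure) and than oligomerisation. The substrate secures this because either aldehyde may be the donor and both modes converge on the same arene; the acetate-buffered, weakly basic carbene system and the irreversible aromatisation are the supporting measures.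

Step 10
Reactants: 19 5,6,7-trihydroxy-2-(2,3,4,5-tetramethoxyphenyl)-4H-chromen-4-one
Product: 20 Agecorynin F, 5-hydroxy-6,7-dimethoxy-2-(2,3,4,5-tetramethoxyphenyl)-4H-chromen-4-one
Conditions: Me2SO4 (2.1 equiv), K2CO3 (2.5 equiv), acetone, reflux, argon
Reagents that add atoms: dimethyl sulfate, COS(=O)(=O)OC
Why: Williamson-type O-methylation in which the C5 hydroxyl, hydrogen-bonded to the C4 carbonyl, is much less acidic and nucleophilic than the C6 and C7 phenols, so two equivalents of the methylating agent should stop at the 6,7-dimethyl ether.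

Compound list
1 | 1,2,3,4-tetramethoxybenzene | COc1ccc(OC)c(OC)c1OC | starting material
2 | 1-iodo-2,3,4,5-tetramethoxybenzene | COc1cc(I)c(OC)c(OC)c1OC | intermediate
3 | propiolic acid | C#CC(=O)O | starting material
4 | 3-(2,3,4,5-tetramethoxyphenyl)prop-2-ynoic acid | COc1cc(C#CC(=O)O)c(OC)c(OC)c1OC | intermediate
5 | tert-butyl acetoacetate | CC(=O)CC(=O)OC(C)(C)C | starting material
6 | 3-(2,3,4,5-tetramethoxyphenyl)prop-2-ynoyl chloride | COc1cc(C#CC(Cl)=O)c(OC)c(OC)c1OC | intermediate
7 | tert-butyl 2-acetyl-3-oxo-5-(2,3,4,5-tetramethoxyphenyl)pent-4-ynoate | CC(=O)C(C(=O)OC(C)(C)C)C(=O)C#Cc1cc(OC)c(OC)c(OC)c1OC | intermediate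
8 | tert-butyl 2-methyl-4-oxo-6-(2,3,4,5-tetramethoxyphenyl)-4H-pyran-3-carboxylate | CC1=C(C(=O)OC(C)(C)C)C(=O)C=C(O1)c1cc(OC)c(OC)c(OC)c1OC | intermediate
9 | 2-methyl-4-oxo-6-(2,3,4,5-tetramethoxyphenyl)-4H-pyran-3-carboxylic acid | CC1=C(C(=O)O)C(=O)C=C(O1)c1cc(OC)c(OC)c(OC)c1OC | intermediate
10 | (trimethylsilyl)diazomethane | C[Si](C)(C)C=[N+]=[N-] | starting material
11 | 2-methyl-4-oxo-6-(2,3,4,5-tetramethoxyphenyl)-4H-pyran-3-carbonyl chloride | CC1=C(C(Cl)=O)C(=O)C=C(O1)c1cc(OC)c(OC)c(OC)c1OC | intermediate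
12 | 3-(2-diazoacetyl)-2-methyl-6-(2,3,4,5-tetramethoxyphenyl)-4H-pyran-4-one | CC1=C(C(=O)C=[N+]=[N-])C(=O)C=C(O1)c1cc(OC)c(OC)c(OC)c1OC | intermediate
13 | 2-[2-methyl-4-oxo-6-(2,3,4,5-tetramethoxyphenyl)-4H-pyran-3-yl]-2-oxoacetaldehyde | CC1=C(C(=O)C=O)C(=O)C=C(O1)c1cc(OC)c(OC)c(OC)c1OC | intermediate
14 | 3-(2,2-dimethoxyacetyl)-2-methyl-6-(2,3,4,5-tetramethoxyphenyl)-4H-pyran-4-one | CC1=C(C(=O)C(OC)OC)C(=O)C=C(O1)c1cc(OC)c(OC)c(OC)c1OC | intermediate
15 | N,N-dimethylformamide dimethyl acetal | COC(OC)N(C)C | starting material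
16 | 3-(2,2-dimethoxyacetyl)-2-[(E)-2-(dimethylamino)ethenyl]-6-(2,3,4,5-tetramethoxyphenyl)-4H-pyran-4-one | CN(C)/C=C/C1=C(C(=O)C(OC)OC)C(=O)C=C(O1)c1cc(OC)c(OC)c(OC)c1OC | intermediate
17 | 2-oxo-2-[4-oxo-2-(2-oxoethyl)-6-(2,3,4,5-tetramethoxyphenyl)-4H-pyran-3-yl]acetaldehyde | O=CCC1=C(C(=O)C=O)C(=O)C=C(O1)c1cc(OC)c(OC)c(OC)c1OC | intermediate
18 | 6-hydroxy-2-(2,3,4,5-tetramethoxyphenyl)-6,8-dihydro-4H-chromene-4,5,7-trione (racemic, transient) | O=C1CC2=C(C(=O)C1O)C(=O)C=C(O2)c1cc(OC)c(OC)c(OC)c1OC | intermediate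
19 | 5,6,7-trihydroxy-2-(2,3,4,5-tetramethoxyphenyl)-4H-chromen-4-one | COc1cc(-c2cc(=O)c3c(O)c(O)c(O)cc3o2)c(OC)c(OC)c1OC | intermediate
20 | Agecorynin F, 5-hydroxy-6,7-dimethoxy-2-(2,3,4,5-tetramethoxyphenyl)-4H-chromen-4-one | COc1cc(-c2cc(=O)c3c(O)c(OC)c(OC)cc3o2)c(OC)c(OC)c1OC | target

Total step count: 10. Longest linear sequence: 10 steps (1 to 20).

Steps most likely to fail

1. Step 9. Enolisation of the C8 methylene may lead to aldol closure onto the glyoxal faster than the carbene generates the acyl anion equivalent, or the dialdehyde may oligomerise, so that ring A does not form. The fallback is the classical chalcone route and sets out from 1. Rieche formylation (Cl2CHOMe, TiCl4, CH2Cl2, 0 °C) should give 2,3,4,5-tetramethoxybenzaldehyde F1. Claisen–Schmidt condensation with commercial 1-(6-hydroxy-2,3,4-trimethoxyphenyl)ethanone (KOH, EtOH, rt) should give (E)-1-(6-hydroxy-2,3,4-trimethoxyphenyl)-3-(2,3,4,5-tetramethoxyphenyl)prop-2-en-1-one F2. Oxidative cyclisation (I2 cat., DMSO, 120 °C) should give 5,6,7-trimethoxy-2-(2,3,4,5-tetramethoxyphenyl)-4H-chromen-4-one F3. Chelation-directed cleavage of the C5 methyl ether next to the C4 carbonyl (BCl3, CH2Cl2, −20 °C) comes back to the route at 20.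

2. Step 8. The deactivated α-keto acetal may hydrolyse incompletely under conditions the product tolerates, or acid may promote aldol condensation once both aldehydes are free. The fallback uses an orthogonal mask that is removed at neutral pH and sets out from 13. Thioacetalisation (EtSH, BF3·OEt2, CH2Cl2, 0 °C) should give 3-[2,2-bis(ethylsulfanyl)acetyl]-2-methyl-6-(2,3,4,5-tetramethoxyphenyl)-4H-pyran-4-one F4. Enamination with 15 (toluene, 90 °C) should give 3-[2,2-bis(ethylsulfanyl)acetyl]-2-[(E)-2-(dimethylamino)ethenyl]-6-(2,3,4,5-tetramethoxyphenyl)-4H-pyran-4-one F5. Brief hydrolysis (1 M aq. HCl, THF, 0 °C) should cleave only the enamine and give 2-{3-[2,2-bis(ethylsulfanyl)acetyl]-4-oxo-6-(2,3,4,5-tetramethoxyphenyl)-4H-pyran-2-yl}acetaldehyde F6. Alkylative hydrolysis of the dithioacetal (MeI, CaCO3, MeCN/H2O, 40 °C) comes back to the route at 17.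

3. Step 5. The acid chloride may be lost through vinylogous ketene formation at the C2 methyl, or the diazoalkane may add as a dipole to the doubly activated pyranone double bond. The fallback avoids diazo chemistry and sets out from 11, made from 9 as in step 5. Acylation of tris(trimethylsilyloxy)ethene (neat, 95 °C) followed by aq. HCl/dioxane should give 2-hydroxy-3-[2-methyl-4-oxo-6-(2,3,4,5-tetramethoxyphenyl)-4H-pyran-3-yl]-3-oxopropanoic acid F7. On warming this should decarboxylate to 3-(2-hydroxyacetyl)-2-methyl-6-(2,3,4,5-tetramethoxyphenyl)-4H-pyran-4-one F8. Oxidation of the primary ketol (Dess–Martin periodinane, NaHCO3, CH2Cl2) comes back to the route at 13, which is acetalised to 14 as in step 6.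

Further compounds
F1 | step 9 | 2,3,4,5-tetramethoxybenzaldehyde | COc1cc(C=O)c(OC)c(OC)c1OC
F2 | step 9 | (E)-1-(6-hydroxy-2,3,4-trimethoxyphenyl)-3-(2,3,4,5-tetramethoxyphenyl)prop-2-en-1-one | COc1cc(/C=C/C(=O)c2c(O)cc(OC)c(OC)c2OC)c(OC)c(OC)c1OC
F3 | step 9 | 5,6,7-trimethoxy-2-(2,3,4,5-tetramethoxyphenyl)-4H-chromen-4-one | COc1cc(-c2cc(=O)c3c(OC)c(OC)c(OC)cc3o2)c(OC)c(OC)c1OC
F4 | step 8 | 3-[2,2-bis(ethylsulfanyl)acetyl]-2-methyl-6-(2,3,4,5-tetramethoxyphenyl)-4H-pyran-4-one | CC1=C(C(=O)C(SCC)SCC)C(=O)C=C(O1)c1cc(OC)c(OC)c(OC)c1OC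
F5 | step 8 | 3-[2,2-bis(ethylsulfanyl)acetyl]-2-[(E)-2-(dimethylamino)ethenyl]-6-(2,3,4,5-tetramethoxyphenyl)-4H-pyran-4-one | CN(C)/C=C/C1=C(C(=O)C(SCC)SCC)C(=O)C=C(O1)c1cc(OC)c(OC)c(OC)c1OC
F6 | step 8 | 2-{3-[2,2-bis(ethylsulfanyl)acetyl]-4-oxo-6-(2,3,4,5-tetramethoxyphenyl)-4H-pyran-2-yl}acetaldehyde | O=CCC1=C(C(=O)C(SCC)SCC)C(=O)C=C(O1)c1cc(OC)c(OC)c(OC)c1OC
F7 | step 5 | 2-hydroxy-3-[2-methyl-4-oxo-6-(2,3,4,5-tetramethoxyphenyl)-4H-pyran-3-yl]-3-oxopropanoic acid | CC1=C(C(=O)C(O)C(=O)O)C(=O)C=C(O1)c1cc(OC)c(OC)c(OC)c1OC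
F8 | step 5 | 3-(2-hydroxyacetyl)-2-methyl-6-(2,3,4,5-tetramethoxyphenyl)-4H-pyran-4-one | CC1=C(C(=O)CO)C(=O)C=C(O1)c1cc(OC)c(OC)c(OC)c1OC
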